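## Retrosynthetic overview

1. Numbering follows benzo[7]annulene: C5 spiro, C6 H2, C7 and C8 CH(CH3), C9 CH(OBz). The C4a–C5 bond is made last by para-selective phenolic oxidative coupling of an open-chain phenol benzoate. This closes the seven-membered ring and dearomatises the syringyl ring to the spiro-dienone.
2. The open-chain benzoate comes from an aryl ketone. C9 is carried at the acyl level, and the carbinol is set by catalyst-controlled reduction before benzoylation.
3. The aryl ketone comes from a syringyl-type benzylic Grignard reagent, cis-3,4-dimethyl-β-lactone and 3,4,5-trimethoxyphenyllithium. C6–C7 and C9–C9a are both made in one flask on the lactone, a chiral 1,3-dielectrophile obtained from propionyl chloride and acetaldehyde in one catalytic asymmetric event.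
4. Enabling feature: in the bridge C7–C8–C9 of the seven-membered ring the only heteroatom sits on C9, 1,3 to C7. C9/C8/C7 therefore map onto C2/C3/C4 of an oxetan-2-one, and trans-7,8-dimethyl equals a cis-lactone plus one inversion. Spiro C5 is not a stereocentre, because the 3',5'-dimethoxycyclohexadienone ring has a mirror plane, so the late ring closure adds no stereochemical problem.
5. Ring order: the oxetanone is a temporary ring, made in step 1 and opened in step 5. The seven-membered carbocycle and the dienone ring form together in step 9. All benzene rings are bought.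

Key step: step 5

Assumption: the quinidine-derived catalyst is taken to give the (3S,4R)-lactone, by analogy with the sense of induction of cinchona-catalysed ketene reactions. If the sense were opposite, the pseudo-enantiomeric O-TMS-quinine would be used.

## Route

**Step 1**
Reactants: 1 propionyl chloride; 2 acetaldehyde
Product: 4 (3S,4R)-3,4-dimethyloxetan-2-one (cis), via methylketene 3 (not isolated)
Conditions: O-TMS-quinidine (10 mol %), LiClO4, i-Pr2NEt, CH2Cl2/Et2O, −78 °C, slow addition of 1
Reagents that add atoms: none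
Why: Alkaloid-catalysed ketene–aldehyde cyclocondensation (formal aldol–lactonisation): base-generated 3 is bound by the chiral tertiary amine as a (Z)-ammonium enolate that adds to Li+-activated 2 through a closed transition state and lactonises, so the catalyst should set both stereocentres in one event and the cis relation follows from the enolate geometry.

**Step 2**
Reactants: 5 syringaldehyde (4-hydroxy-3,5-dimethoxybenzaldehyde)
Product: 6 3,5-dimethoxy-4-[(triisopropylsilyl)oxy]benzaldehyde
Conditions: TIPSCl, imidazole, DMF, rt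
Reagents that add atoms: triisopropylsilyl chloride, CC(C)[Si](Cl)(C(C)C)C(C)C
Why: Standard silylation of a phenol; the bulky silyl ether should survive the Grignard, aryllithium and borane steps and later leaves with fluoride without loss of a benzoate.

**Step 3**
Reactants: 6 3,5-dimethoxy-4-[(triisopropylsilyl)oxy]benzaldehyde
Product: 7 {3,5-dimethoxy-4-[(triisopropylsilyl)oxy]phenyl}methanol
Conditions: NaBH4, MeOH, 0 °C
Reagents that add atoms: none
Why: Borohydride reduction of an aromatic aldehyde; no stereocentre is formed and the silyl ether is inert.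

**Step 4**
Reactants: 7 {3,5-dimethoxy-4-[(triisopropylsilyl)oxy]phenyl}methanol
Product: 9 [4-(chloromethyl)-2,6-dimethoxyphenoxy]triisopropylsilane, via benzylic mesylate 8 (not isolated)
Conditions: MsCl, Et3N, CH2Cl2, 0 °C to rt
Reagents that add atoms: methanesulfonyl chloride, CS(=O)(=O)Cl
Why: Mesylation of an electron-rich benzylic alcohol followed by in situ SN2 displacement of the sulfonate by the liberated chloride, a usual mild route to acid-sensitive benzylic chlorides.

**Step 5**
Reactants: 9 [4-(chloromethyl)-2,6-dimethoxyphenoxy]triisopropylsilane; 4 (3S,4R)-3,4-dimethyloxetan-2-one; 10 5-bromo-1,2,3-trimethoxybenzene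
Product: 15 (2S,3R)-4-{3,5-dimethoxy-4-[(triisopropylsilyl)oxy]phenyl}-2,3-dimethyl-1-(3,4,5-trimethoxyphenyl)butan-1-one, via benzylic Grignard reagent 11 (not isolated), via magnesium carboxylate 12 (not isolated), via aryllithium 13 (not isolated), via gem-dialkoxide 14 (not isolated)
Conditions: (i) 9, Mg, THF, 0 °C; (ii) 4, CuBr·SMe2 (10 mol %), THF/Me2S, −40 to 0 °C; (iii) 13 [from 10, n-BuLi, THF, −78 °C], −78 to 0 °C; (iv) 1 M HCl, 0 °C
Reagents that add atoms: none
Why: Catalytic Cu(I) turns Grignard reagent 11 into a soft magnesiocuprate that attacks C4 of the strained lactone 4 anti to the C4–O bond (Cu-catalysed SN2 alkyl–oxygen opening of a β-lactone by a Grignard reagent), which forms the CH2–CH(CH3) bond with inversion, leaves the C3 methyl centre untouched and so converts the cis-lactone into the threo-2,3-dimethyl carboxylate 12. Carboxylate 12 is inert to the remaining Grignard reagent and no longer carries a β-leaving group, yet it accepts one equivalent of the harder aryllithium 13 (ketone synthesis from a carboxylate salt and an organolithium), which forms the aryl–C(O) bond. The gem-dialkoxide 14 cannot collapse before the acidic quench, so no ketone coexists with 13 and over-addition is excluded. No ring is closed in this step; the temporary oxetanone ring is opened, and its strain pays for substitution at a secondary carbon. No new stereocentre is created: both centres of 15 are relayed from the catalytic event of step 1, one by inversion and one by retention. The step needs alkyl–O rather than acyl–O attack, secured by the strain-activated C4–O bond together with the soft Cu(I) nucleophile in Me2S, and it needs each terminus of the C3 unit to meet its own partner, secured because after ring opening the anionic carboxylate is the only electrophile left for the hard nucleophile added second.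

**Step 6**
Reactants: 15 (2S,3R)-aryl ketone
Product: 16 (1R,2S,3R)-4-{3,5-dimethoxy-4-[(triisopropylsilyl)oxy]phenyl}-2,3-dimethyl-1-(3,4,5-trimethoxyphenyl)butan-1-ol
Conditions: Me-CBS (0.5 equiv, whichever enantiomer gives the (1R)-alcohol), BH3·SMe2, toluene, −30 °C; then MeOH
Reagents that add atoms: none
Why: Corey–Bakshi–Shibata reduction: the chosen oxazaborolidine enantiomer binds the ketone with the aryl group as the large substituent and should deliver hydride to the face that gives the (1R)-carbinol, syn to the C2 methyl group, with catalyst control overriding the modest Felkin–Anh preference of the substrate for the epimer.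

**Step 7**
Reactants: 16 (1R,2S,3R)-alcohol
Product: 17 (1R,2S,3R)-4-{3,5-dimethoxy-4-[(triisopropylsilyl)oxy]phenyl}-2,3-dimethyl-1-(3,4,5-trimethoxyphenyl)butyl benzoate
Conditions: BzCl, Et3N, DMAP (cat.), CH2Cl2, 0 °C to rt
Reagents that add atoms: benzoyl chloride, O=C(Cl)c1ccccc1
Why: DMAP-catalysed O-acylation under basic conditions; the C–O bond of the carbinol is not broken, so its configuration is retained.

**Step 8**
Reactants: 17 silyl-protected benzoate
Product: 18 (1R,2S,3R)-4-(4-hydroxy-3,5-dimethoxyphenyl)-2,3-dimethyl-1-(3,4,5-trimethoxyphenyl)butyl benzoate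
Conditions: TBAF, AcOH, THF, 0 °C
Reagents that add atoms: none
Why: Fluoride-induced cleavage of a phenolic silyl ether, buffered with acetic acid so that neither fluoride nor phenoxide attacks the benzoate.

**Step 9**
Reactants: 18 phenol benzoate
Product: 19 (7R,8S,9R)-2,3,3',4,5'-pentamethoxy-7,8-dimethyl-4'-oxo-6,7,8,9-tetrahydrospiro[benzo[7]annulene-5,1'-cyclohexa[2,5]diene]-9-yl benzoate (target)
Conditions: PhI(OAc)2, (CF3)2CHOH, 0 °C
Reagents that add atoms: none
Why: Hypervalent-iodine phenolic oxidative coupling (dearomatising spirocyclisation, the presumed biosynthetic closure): two-electron oxidation of the 2,6-dimethoxyphenol makes its para carbon electrophilic, C2 of the trimethoxyphenyl ring (ortho and para to methoxy groups) attacks it in a seven-membered closure in a non-nucleophilic solvent, the new quaternary carbon is not a stereocentre because the two dienone halves are identical, and the three existing centres are not touched.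

## Compound list

| No. | Name | SMILES | Role |
|---|---|---|---|
| 1 | propionyl chloride | CCC(=O)Cl | starting material |
| 2 | acetaldehyde | CC=O | starting material |
| 3 | methylketene | CC=C=O | intermediate |
| 4 | (3S,4R)-3,4-dimethyloxetan-2-one | O=C1O[C@H](C)[C@@H]1C | intermediate |
| 5 | syringaldehyde | COc1cc(C=O)cc(OC)c1O | starting material |
| 6 | 3,5-dimethoxy-4-[(triisopropylsilyl)oxy]benzaldehyde | COc1cc(C=O)cc(OC)c1O[Si](C(C)C)(C(C)C)C(C)C | intermediate |
| 7 | {3,5-dimethoxy-4-[(triisopropylsilyl)oxy]phenyl}methanol | COc1cc(CO)cc(OC)c1O[Si](C(C)C)(C(C)C)C(C)C | intermediate |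
| 8 | 3,5-dimethoxy-4-[(triisopropylsilyl)oxy]benzyl methanesulfonate | COc1cc(COS(C)(=O)=O)cc(OC)c1O[Si](C(C)C)(C(C)C)C(C)C | intermediate |
| 9 | [4-(chloromethyl)-2,6-dimethoxyphenoxy]triisopropylsilane | COc1cc(CCl)cc(OC)c1O[Si](C(C)C)(C(C)C)C(C)C | intermediate |
| 10 | 5-bromo-1,2,3-trimethoxybenzene | COc1cc(Br)cc(OC)c1OC | starting material |
| 11 | {3,5-dimethoxy-4-[(triisopropylsilyl)oxy]benzyl}magnesium chloride | COc1cc(C[Mg]Cl)cc(OC)c1O[Si](C(C)C)(C(C)C)C(C)C | intermediate |
| 12 | chloromagnesium (2S,3R)-4-{3,5-dimethoxy-4-[(triisopropylsilyl)oxy]phenyl}-2,3-dimethylbutanoate | COc1cc(C[C@@H](C)[C@H](C)C(=O)O[Mg]Cl)cc(OC)c1O[Si](C(C)C)(C(C)C)C(C)C | intermediate |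
| 13 | (3,4,5-trimethoxyphenyl)lithium | [Li]c1cc(OC)c(OC)c(OC)c1 | intermediate |
| 14 | mixed lithium/chloromagnesium gem-dialkoxide (metallated hydrate of 15; dialkoxide carbon undefined) | COc1cc(C[C@@H](C)[C@H](C)C(O[Li])(O[Mg]Cl)c2cc(OC)c(OC)c(OC)c2)cc(OC)c1O[Si](C(C)C)(C(C)C)C(C)C | intermediate |
| 15 | (2S,3R)-4-{3,5-dimethoxy-4-[(triisopropylsilyl)oxy]phenyl}-2,3-dimethyl-1-(3,4,5-trimethoxyphenyl)butan-1-one | COc1cc(C[C@@H](C)[C@H](C)C(=O)c2cc(OC)c(OC)c(OC)c2)cc(OC)c1O[Si](C(C)C)(C(C)C)C(C)C | intermediate |
| 16 | (1R,2S,3R)-4-{3,5-dimethoxy-4-[(triisopropylsilyl)oxy]phenyl}-2,3-dimethyl-1-(3,4,5-trimethoxyphenyl)butan-1-ol | COc1cc(C[C@@H](C)[C@H](C)[C@@H](O)c2cc(OC)c(OC)c(OC)c2)cc(OC)c1O[Si](C(C)C)(C(C)C)C(C)C | intermediate |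
| 17 | (1R,2S,3R)-4-{3,5-dimethoxy-4-[(triisopropylsilyl)oxy]phenyl}-2,3-dimethyl-1-(3,4,5-trimethoxyphenyl)butyl benzoate | COc1cc(C[C@@H](C)[C@H](C)[C@@H](OC(=O)c2ccccc2)c2cc(OC)c(OC)c(OC)c2)cc(OC)c1O[Si](C(C)C)(C(C)C)C(C)C | intermediate |
| 18 | (1R,2S,3R)-4-(4-hydroxy-3,5-dimethoxyphenyl)-2,3-dimethyl-1-(3,4,5-trimethoxyphenyl)butyl benzoate | COc1cc(C[C@@H](C)[C@H](C)[C@@H](OC(=O)c2ccccc2)c2cc(OC)c(OC)c(OC)c2)cc(OC)c1O | intermediate |
| 19 | (7R,8S,9R)-2,3,3',4,5'-pentamethoxy-7,8-dimethyl-4'-oxo-6,7,8,9-tetrahydrospiro[benzo[7]annulene-5,1'-cyclohexa[2,5]diene]-9-yl benzoate | COC1=CC2(C=C(OC)C1=O)C[C@@H](C)[C@H](C)[C@@H](OC(=O)c1ccccc1)c1cc(OC)c(OC)c(OC)c12 | target |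

## Step count and risks

Total step count: 9. Longest linear sequence: 8 (steps 2 to 9).

**Steps most likely to fail**

1. **Step 5.** C4 of lactone 4 is secondary and flanked by the C3 methyl group. The copper reagent may therefore attack the acyl carbon, or act as a base and trigger β-elimination. In the second stage the aryllithium may enolise the carboxylate instead of adding.

   The fallback sets out from 11 and returns at 16. Grignard reagent 11 opens the commercial, α-unsubstituted (R)-4-methyloxetan-2-one under the same Cu(I) catalysis. This site is less hindered and reacts with inversion, giving (3R)-4-{3,5-dimethoxy-4-[(triisopropylsilyl)oxy]phenyl}-3-methylbutanoic acid F1. Activation with pivaloyl chloride and coupling with lithiated (S)-4-benzyloxazolidin-2-one gives the N-acyl oxazolidinone F2. NaHMDS/MeI methylates its (Z)-enolate on the face opposite to the benzyl group and gives the (2S,3R)-dimethyl imide F3. LiBH4 then releases the primary alcohol F4, and Dess–Martin oxidation gives the aldehyde F5. Aryllithium 13 adds to F5 under Felkin–Anh control, which favours the syn carbinol 16 directly.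

2. **Step 9.** The oxidised phenol may lose a benzylic proton and be diverted through a quinone methide into a six-membered closure. It may also be captured by solvent, or the product may undergo an acid-induced dienone–phenol shift to the eight-membered biaryl.

   The fallback sets out from 16 and returns at 19. Alkoxide- and methoxy-directed ortho-lithiation of 16 (n-BuLi, TMEDA) followed by iodine gives the 2-iodo-3,4,5-trimethoxyphenyl carbinol F7. Benzoylation gives the iodo benzoate F8, and buffered TBAF gives the iodo phenol F9. A Pd(0)/biarylphosphine-catalysed intramolecular arylative dearomatisation of the phenolate (K2CO3, dioxane, heat) then forms the aryl–spiro bond without any oxidant and gives 19.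

3. **Step 6.** Facial selectivity may be poor, because catalyst control works against the Felkin–Anh bias and the hindered ketone leaves room for uncatalysed borane reduction.

   The fallback sets out from 15 and returns at 17. L-Selectride (THF, −78 °C) follows the substrate bias and gives the (1S,2S,3R)-alcohol F6. A Mitsunobu reaction with benzoic acid (PPh3, DIAD) installs the benzoate with inversion and gives 17.

## Further compounds

F1 | step 5 | (3R)-4-{3,5-dimethoxy-4-[(triisopropylsilyl)oxy]phenyl}-3-methylbutanoic acid | COc1cc(C[C@@H](C)CC(=O)O)cc(OC)c1O[Si](C(C)C)(C(C)C)C(C)C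
F2 | step 5 | (4S)-4-benzyl-3-[(3R)-4-{3,5-dimethoxy-4-[(triisopropylsilyl)oxy]phenyl}-3-methylbutanoyl]-1,3-oxazolidin-2-one | COc1cc(C[C@@H](C)CC(=O)N2[C@@H](Cc3ccccc3)COC2=O)cc(OC)c1O[Si](C(C)C)(C(C)C)C(C)C
F3 | step 5 | (4S)-4-benzyl-3-[(2S,3R)-4-{3,5-dimethoxy-4-[(triisopropylsilyl)oxy]phenyl}-2,3-dimethylbutanoyl]-1,3-oxazolidin-2-one | COc1cc(C[C@@H](C)[C@H](C)C(=O)N2[C@@H](Cc3ccccc3)COC2=O)cc(OC)c1O[Si](C(C)C)(C(C)C)C(C)C
F4 | step 5 | (2S,3R)-4-{3,5-dimethoxy-4-[(triisopropylsilyl)oxy]phenyl}-2,3-dimethylbutan-1-ol | COc1cc(C[C@@H](C)[C@H](C)CO)cc(OC)c1O[Si](C(C)C)(C(C)C)C(C)C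
F5 | step 5 | (2S,3R)-4-{3,5-dimethoxy-4-[(triisopropylsilyl)oxy]phenyl}-2,3-dimethylbutanal | COc1cc(C[C@@H](C)[C@H](C)C=O)cc(OC)c1O[Si](C(C)C)(C(C)C)C(C)C
F6 | step 6 | (1S,2S,3R)-4-{3,5-dimethoxy-4-[(triisopropylsilyl)oxy]phenyl}-2,3-dimethyl-1-(3,4,5-trimethoxyphenyl)butan-1-ol | COc1cc(C[C@@H](C)[C@H](C)[C@H](O)c2cc(OC)c(OC)c(OC)c2)cc(OC)c1O[Si](C(C)C)(C(C)C)C(C)C
F7 | step 9 | (1R,2S,3R)-4-{3,5-dimethoxy-4-[(triisopropylsilyl)oxy]phenyl}-1-(2-iodo-3,4,5-trimethoxyphenyl)-2,3-dimethylbutan-1-ol | COc1cc(C[C@@H](C)[C@H](C)[C@@H](O)c2cc(OC)c(OC)c(OC)c2I)cc(OC)c1O[Si](C(C)C)(C(C)C)C(C)C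
F8 | step 9 | (1R,2S,3R)-4-{3,5-dimethoxy-4-[(triisopropylsilyl)oxy]phenyl}-1-(2-iodo-3,4,5-trimethoxyphenyl)-2,3-dimethylbutyl benzoate | COc1cc(C[C@@H](C)[C@H](C)[C@@H](OC(=O)c2ccccc2)c2cc(OC)c(OC)c(OC)c2I)cc(OC)c1O[Si](C(C)C)(C(C)C)C(C)C
F9 | step 9 | (1R,2S,3R)-4-(4-hydroxy-3,5-dimethoxyphenyl)-1-(2-iodo-3,4,5-trimethoxyphenyl)-2,3-dimethylbutyl benzoate | COc1cc(C[C@@H](C)[C@H](C)[C@@H](OC(=O)c2ccccc2)c2cc(OC)c(OC)c(OC)c2I)cc(OC)c1O
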